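The runs stem from a simulated flask with made-up constants; scatter was added.

Waiting cannot help the blue flask: from 50.0 min to 180 min its target reads between 31.8% and 32.7%, with a mean of 32.3%, while starting material still reads 66.9%. Nor does this stop look like an equilibrium reached. The red flask, with less partner, levels off near 22.2% and stood at 92.3% of that level by 12.0 min, whereas the blue flask stood at 85.4% of its level by 15.0 min. Between these two runs, which differ in partner, more partner goes with a longer run and a higher stop, which reads as a catalyst being lost. On that reading, taking target out gains nothing, and the decision is whether a fresh dose of catalyst is worth its material.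

| setting | blue | red | flask |
|---|---|---|---|
| starting material | 0.80 M | 0.80 M | 0.80 M |
| second substrate | 0.40 M | 0.40 M | 0.400 M |
| partner | 1.6 M | 1.1 M | 1.60 M |
| capture agent | 0.80 M | 0.80 M | 0.800 M |
| free catalyst | 4 mM | 4 mM | 4.0 mM |
| remark | the very flask that is asked about, followed so far | run made earlier |  |
| time |  |  | 4.0 h |

| run | time / min | target / % | starting material / % |
|---|---|---|---|
| blue | 15.0 | 27.6 | 72.8 |
| blue | 30.0 | 31.6 | 68.8 |
| blue | 50.0 | 32.5 | 67.1 |
| blue | 90.0 | 32.7 | 67.8 |
| blue | 180 | 31.8 | 66.9 |
| red | 2.00 | 7.4 | 93.2 |
| red | 6.00 | 14.7 | 84.8 |
| red | 12.0 | 20.5 | 79.7 |
| red | 20.0 | 21.7 | 77.6 |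
| red | 25.0 | 22.7 | 77.5 |

(scatter of a reading: 0.3 percentage points)

- gamma: at 4.0 h add free catalyst, 100% of the amount charged, then wait 80 min
- eta: at 4.0 h take out 90% of the target then present, then wait 80 min
- epsilon: change nothing and wait 80 min more

- target, in percent of the starting material first charged, at 4.0 h
- what to do for the largest gain in target; "none" if nothing gains more than 2 percentage points (gamma / eta / epsilon / none)
- target present, with what was taken out counted in, in percent of the starting material first charged, after gamma
- target present, with what was taken out counted in, in percent of the starting material first charged, after eta

- target taken out counts as made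
- additions bring no volume worth counting

Dividing the rate of target formation by the rate of catalyst loss removes time. Summed over a run until the catalyst is lost, that ratio gives the turnover number N, the target made per catalyst charged. The level read in the blue run stands for 0.259 M of target from 4 mM, so N reads 64.7. The level read in the red run stands for 0.178 M, so N reads 44.4. Assume that each target costs one partner, and take mean partner as the mean of the charge and the charge less the target made: 1.47 M in blue and 1.01 M in red. Then N over mean partner reads 44.0 /M in blue and 43.9 /M in red. The carried quantity is s = 43.9 /M, the turnover number per unit of mean partner.

At 4.0 h the blue flask should hold 1.34 M of partner. A fresh 4.00 mM of free catalyst, with s and the mean partner during the dose, is then reckoned to make 0.217 M more target. This reckoning therefore expects 59.4% after gamma, and 32.3% both now and after eta.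

The forecast gives 32.3%, chooses gamma, and puts gamma at 49% (44% to 50.3%), below this reckoning, on the ground that “second substrate caps the yield at 50%”, with 32.3% after eta.

The flask gives 32.6%, then 57.5% after gamma, a gain of 25 percentage points, and 32.6% after eta. The equations are:

    starting material + free catalyst ⇌ catalyst intermediate A (K = 10.0 /M, k = 12.0 /M/min)
    partner + catalyst intermediate A ⇌ free catalyst + target (K = 6.40, k = 150 /M/min)
    second substrate + free catalyst ⇌ catalyst intermediate B (K = 290 /M, k = 12.0 /M/min)
    partner + catalyst intermediate B → free catalyst + second product (k = 180 /M/min)
    catalyst intermediate B + capture agent → trapped intermediate (k = 9.90 /M/min)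

In the flask at 240 min partner stands at 75.7% of its charge, below the 83.8% reckoned, with 0.127 M of second product present. A neighbouring flask charged with 0.016 M of free catalyst ends at 240 min with partner at 32.7% of its charge, so the mean of its charged and its end partner is 1.06 M. There s gives 0.747 M of target, or 93.3% of the starting material charged, and that neighbour stands at 90.3% of target with 9.66% of starting material left.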